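The 6.0 min of these flasks, against the 80.0 s of the summer run's last reading, is where your hunch puts the loss of target, and we would judge these flasks by what is left of the substrate and by how much of the remainder still stands as target.

in all of them: substrate 0.64 M

| run | reagent | temperature | remark | time |
|---|---|---|---|---|
| summer | 4.5 equiv | 45 °C | run made earlier |  |
| maple | 3.00 equiv | 45 °C |  | 6.0 min |
| birch | 3.00 equiv | −30 °C |  | 6.0 min |
| cedar | 3.00 equiv | 20 °C |  | 6.0 min |
| oak | 3.00 equiv | −5 °C |  | 6.0 min |

summer run (percent of the substrate charged)

| time / s | target / % | substrate / % |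
|---|---|---|
| 10.0 | 21.3 | 34.0 |
| 25.0 | 24.6 | 19.0 |
| 50.0 | 21.3 | 6.8 |
| 80.0 | 18.5 | 1.7 |

(scatter of a reading: 0.5 percentage points)

- a reading or a percentage of target counts all its forms, free or not
- the earlier runs do not show what temperature does; that part of a forecast is a guess

1. the flask with the highest amount of target, in percent of the substrate charged ("all alike" if they lie within 1.5 percentage points) (maple / birch / cedar / oak / all alike)
2. final target, as a percentage of the substrate charged, in maple
3. final target, as a percentage of the substrate charged, in birch
4. final target, as a percentage of the substrate charged, in cedar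
5. final target, as a percentage of the substrate charged, in oak

Take the substrate first. In the summer run its fraction left falls from 19.0% to 1.7% between 25.0 s and 80.0 s, a tail rate of 0.0439 s⁻¹. If that rate scales with the reagent, which is our assumption, maple keeps 0.00266% after 6.0 min, so its final target is simply the share of reacted substrate that remains target.

Dividing target by one minus substrate left gives that share, the yield on converted substrate: 30.4%, 22.9% and 18.8% at the last three readings. It is falling ever more slowly. Fitting a single exponential to that slowing gives a rate of 0.0293 s⁻¹ and a resting value, the resting kept share, of 15.9%. That is our number for maple, read through a scatter of 0.5 percentage points.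

Temperature is a guess. If every rate slowed alike, a slowdown of 14.4 would put the summer run's highest target reading, 24.6%, at 6.0 min, and we bet on cedar landing near it, with oak and birch behind.

The forecast gives maple 7%, birch 1%, cedar 21% and oak 9%, with cedar highest, and says of maple that “target still peaks early and then decays”.

The flasks give maple 17.4%, birch 0.0350%, cedar 31.2% and oak 6.60%, so cedar holds most.

    intermediate → target (k = 0.00800 s⁻¹, Ea = 75.0 kJ mol⁻¹)
    target ⇌ isomer of the product (K = 8.50, k = 0.00470 s⁻¹, Ea = 93.0 kJ mol⁻¹, ΔH = −18.0 kJ mol⁻¹)
    crystals ⇌ target, rate k3*(cs3 - [target]) while solid is left; crystals form when [target] > cs3 (solubility = 0.470 M, k = 0.290 s⁻¹)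
    reagent ⇌ dormant form (K = 0.180, k = 0.00470 s⁻¹, Ea = 87.0 kJ mol⁻¹, ΔH = −75.0 kJ mol⁻¹)
    substrate + reagent ⇌ intermediate (K = 0.700 M⁻¹, k = 0.0260 M⁻¹ s⁻¹, Ea = 57.0 kJ mol⁻¹, ΔH = −15.0 kJ mol⁻¹)
    (constants at 20 °C)

Maple ends with free substrate at 0%, so its kept share is 17.4%, above our 15.9%. Cedar still holds 17% of free substrate at 6.00 min, and its kept share is 37.6%. The neighbouring flask is cedar left until 10 min: free substrate is down to 7.6%, yet target has fallen to 23.3%, so the same division gives 25.2%, with the isomer of the product at 63.7%.

The runs were computed for an exercise; scatter was added.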